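**Retrosynthetic overview**

1. Numbering: C7a = O–CH(aryl) and C8a = CH of the dihydrofuran; C7b = ArCH and C8b = CH2 of the seven-membered ring; ring A = the aryl on C7a; ring B (C9a–C14a) carries C8a on C9a and C7b on C10a; ring C = the aryl on C7b; ring D (C9b–C14b) carries C8b on C9b, C8a on C10b and the furan oxygen on C11b.
2. Feature: ring D is bonded through carbon C10b to C8a and through the C11b oxygen to C7a, the two carbons of what can be a 4-oxystilbene double bond C7a=C8a, and it is already held to ring B by the C8b–C7b bridge. A 5-alkylresorcinol can therefore add across the oxidised alkene as a carbon/oxygen bisnucleophile.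
3. Disconnections: four O–CH3 bonds (last step); then C8a–C10b and C7a–O in one anodic step from stilbene–resorcinol 12, which closes the seven-membered ring first and the dihydrofuran second, with C7b directing C8a and C7a.
4. Precursor: C8a–C9a by Suzuki–Miyaura coupling of aryl bromide 10; C7b–H by asymmetric hydrogenation of triarylethene 8; C7b–C8b by benzyl Grignard addition to diaryl ketone 3, which comes from a Friedel–Crafts acylation.

Key step: step 8

Assumption: which antipode of [Ir(cod)(tBu-PHOX)]BArF gives (S)-9 from (Z)-8 cannot be read safely from a model; one trial run with each antipode fixes it, and the route is written for the antipode that gives (S)-9.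

**Route**

Step 1
Reactants: 1 1-bromo-3,5-dimethoxybenzene; 2 4-methoxybenzoyl chloride
Product: 3 (2-bromo-4,6-dimethoxyphenyl)(4-methoxyphenyl)methanone
Conditions: AlCl3 (1.2 equiv), CH2Cl2, 0 °C
Reagents that add atoms: none
Why: Friedel–Crafts acylation at the 2-position of 1, para to one methoxy group and ortho to the other (the site at which this arene is also formylated), the carbon between the two methoxy groups being more crowded; the low temperature keeps the methoxy group ortho to the new carbonyl intact.

Step 2
Reactants: 4 [3,5-bis(benzyloxy)phenyl]methanol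
Product: 5 1,3-bis(benzyloxy)-5-(chloromethyl)benzene
Conditions: SOCl2, DMF (cat.), CH2Cl2, 0 °C → rt
Reagents that add atoms: thionyl chloride, O=S(Cl)Cl
Why: Standard conversion of a benzylic alcohol into the chloride through its chlorosulfite; the chloride is chosen over the bromide because it gives less Wurtz coupling in the next step.

Step 3
Reactants: 5 1,3-bis(benzyloxy)-5-(chloromethyl)benzene; 3 (2-bromo-4,6-dimethoxyphenyl)(4-methoxyphenyl)methanone
Product: 7 rac-2-[3,5-bis(benzyloxy)phenyl]-1-(2-bromo-4,6-dimethoxyphenyl)-1-(4-methoxyphenyl)ethanol, via [3,5-bis(benzyloxy)benzyl]magnesium chloride 6 (not isolated)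
Conditions: Mg, 2-MeTHF, 0 °C; then 3, LaCl3·2LiCl (0.3 equiv), THF, 0 °C → rt; aq. NH4Cl
Reagents that add atoms: none
Why: Grignard 1,2-addition to a ketone that cannot enolise, with LaCl3·2LiCl activating the shielded carbonyl and the para position of the 4-methoxyphenyl ring blocked against conjugate addition; the aryl bromide does not react with a benzylic Grignard reagent at this temperature.

Step 4
Reactants: 7 rac-2-[3,5-bis(benzyloxy)phenyl]-1-(2-bromo-4,6-dimethoxyphenyl)-1-(4-methoxyphenyl)ethanol
Product: 8 (Z)-2-[2-[3,5-bis(benzyloxy)phenyl]-1-(4-methoxyphenyl)ethenyl]-1-bromo-3,5-dimethoxybenzene (ring D cis to ring B, trans to ring C)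
Conditions: TsOH·H2O (5 mol%), toluene, 90 °C, Dean–Stark trap; recrystallisation
Reagents that add atoms: none
Why: Acid-catalysed unimolecular dehydration of the tertiary bis-benzylic carbinol through its cation, in which reversible protonation of the alkene is expected to equilibrate the geometry towards the Z isomer (ring D and ring C form a planar trans-stilbene unit while the 2,6-disubstituted ring B stands perpendicular), and crystallisation removes remaining E isomer.

Step 5
Reactants: 8 (Z)-2-[2-[3,5-bis(benzyloxy)phenyl]-1-(4-methoxyphenyl)ethenyl]-1-bromo-3,5-dimethoxybenzene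
Product: 9 (S)-2-[2-[3,5-bis(benzyloxy)phenyl]-1-(4-methoxyphenyl)ethyl]-1-bromo-3,5-dimethoxybenzene
Conditions: [Ir(cod)(tBu-PHOX)]BArF (2 mol%; ligand antipode chosen for (S)-9; cod = 1,5-cyclooctadiene, BArF = B[3,5-(CF3)2C6H3]4), H2 (50 bar), CH2Cl2, 25 °C
Reagents that add atoms: none
Why: Asymmetric hydrogenation of an unfunctionalised trisubstituted triaryl alkene with [Ir(cod)(tBu-PHOX)]BArF, a catalyst class that reads the enantioface from the alkene geometry (here fixed as Z) and so sets C7b; aryl bromide, benzyl ethers and methyl ethers are inert under these conditions.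

Step 6
Reactants: 9 (S)-2-[2-[3,5-bis(benzyloxy)phenyl]-1-(4-methoxyphenyl)ethyl]-1-bromo-3,5-dimethoxybenzene
Product: 10 (S)-5-[2-(2-bromo-4,6-dimethoxyphenyl)-2-(4-methoxyphenyl)ethyl]benzene-1,3-diol
Conditions: BCl3 (5 equiv), pentamethylbenzene (6 equiv), CH2Cl2, −78 °C; MeOH, then H2O
Reagents that add atoms: none
Why: Lewis-acid debenzylation with a cation scavenger, in which BCl3 cleaves aryl benzyl ethers at −78 °C while aryl methyl ethers survive and pentamethylbenzene takes up the benzyl cation; it is run before the stilbene is installed so that the acid-sensitive alkene never meets BCl3.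

Step 7
Reactants: 10 (S)-5-[2-(2-bromo-4,6-dimethoxyphenyl)-2-(4-methoxyphenyl)ethyl]benzene-1,3-diol; 11 (E)-[2-(4-methoxyphenyl)ethenyl]boronic acid
Product: 12 (S)-5-[2-[2,4-dimethoxy-6-[(E)-2-(4-methoxyphenyl)ethenyl]phenyl]-2-(4-methoxyphenyl)ethyl]benzene-1,3-diol
Conditions: Pd(OAc)2 (5 mol%), SPhos (10 mol%), K3PO4 (4 equiv), 1,4-dioxane/H2O, 80 °C, argon
Reagents that add atoms: none
Why: Suzuki–Miyaura coupling, in which the biaryl phosphine allows oxidative addition of the ortho-substituted, electron-rich bromide, the alkenylboronic acid transfers its E geometry unchanged, and the free resorcinol is carried as its phenoxide by the extra base.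

Step 8
Reactants: 12 (S)-5-[2-[2,4-dimethoxy-6-[(E)-2-(4-methoxyphenyl)ethenyl]phenyl]-2-(4-methoxyphenyl)ethyl]benzene-1,3-diol
Product: 16 ampelopsin B 4a,11a,13a,4b-tetra-O-methyl ether (7aS,8aS,7bS; C13b hydroxyl free), via stilbene radical cation 13 (not isolated), via ring-closed C7a radical 14 (not isolated), via ring-closed C7a cation 15 (not isolated)
Conditions: constant current (ca. 1 mA/cm2, 2.1 F/mol), undivided cell, graphite anode, Pt cathode, n-Bu4NBF4 (0.1 M), 2,6-lutidine (2 equiv), (CF3)2CHOH/CH2Cl2 4:1, 2 mM in 12, 0 °C → rt, argon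
Reagents that add atoms: none
Why: Proposed new method: one-electron oxidation of the trimethoxystilbene unit of 12, its most easily oxidised π system, gives radical cation 13, whose C8a terminus is attacked by C10b of the tethered resorcinol (ortho to one hydroxyl, para to the other); after proton loss the spin rests on the 4-methoxybenzylic carbon C7a in 14, which is oxidised at a lower potential than 12 to cation 15, and the C11b hydroxyl captures it. The closest known reactions are anodic and chemical oxidative [3+2] couplings of phenols with aryl alkenes, the radical-cation dimerisation of 4-oxygenated stilbenes and propenylbenzenes to dihydrobenzofurans, and anodic couplings of alkene radical cations with tethered arenes; none of them has been used to close two rings on a resorcinol–stilbene. The seven-membered ring closes first by 7-exo-trig attack on C8a (should the resorcinol be oxidised first, its radical adds to the same carbon and the paths converge), and the dihydrofuran closes second by 5-exo-trig capture of the C7a cation by oxygen. C8a is set by C7b: allylic strain with the C11a methoxy group keeps the C7b hydrogen in the plane of ring B, which places C8b with ring D on one face and ring C (pseudo-axial in the new ring) on the other, so ring D adds to its own face of the s-trans styryl group and the C8a hydrogen comes out anti to the C7b hydrogen; the ring A aryl on C7a then takes the position trans to ring B on C8a, which is the kinetic mode of capture and, since the benzylic C7a–O bond can reopen in the acidic anode layer, also the thermodynamic one. The step needs chemoselectivity against closure by ring C (its ortho carbons are meta to the methoxy group and poorly nucleophilic), against bimolecular radical-cation coupling (answered by the 2 mM concentration) and against further oxidation of 16 (it has lost the stilbene chromophore and should be oxidised at a higher potential; the charge is limited to about 2 F/mol).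

Step 9
Reactants: 16 ampelopsin B 4a,11a,13a,4b-tetra-O-methyl ether (7aS,8aS,7bS)
Product: 17 ampelopsin B, (7aS,8aS,7bS)
Conditions: BBr3 (10 equiv), CH2Cl2, −78 °C → rt; MeOH, then H2O
Reagents that add atoms: none
Why: Exhaustive Lewis-acid demethylation of aryl methyl ethers, which leaves the stereocentres alone because C7b and C8a are C–H centres without an ionisable bond and the benzylic C7a–O bond, if it opens under the acid, should reclose to the more stable trans-dihydrofuran.

**Compound list**

1 | 1-bromo-3,5-dimethoxybenzene | COc1cc(Br)cc(OC)c1 | starting material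
2 | 4-methoxybenzoyl chloride | COc1ccc(C(Cl)=O)cc1 | starting material
3 | (2-bromo-4,6-dimethoxyphenyl)(4-methoxyphenyl)methanone | COc1ccc(cc1)C(=O)c1c(Br)cc(OC)cc1OC | intermediate
4 | [3,5-bis(benzyloxy)phenyl]methanol | OCc1cc(OCc2ccccc2)cc(OCc2ccccc2)c1 | starting material
5 | 1,3-bis(benzyloxy)-5-(chloromethyl)benzene | ClCc1cc(OCc2ccccc2)cc(OCc2ccccc2)c1 | intermediate
6 | [3,5-bis(benzyloxy)benzyl]magnesium chloride | Cl[Mg]Cc1cc(OCc2ccccc2)cc(OCc2ccccc2)c1 | intermediate (not isolated)
7 | rac-2-[3,5-bis(benzyloxy)phenyl]-1-(2-bromo-4,6-dimethoxyphenyl)-1-(4-methoxyphenyl)ethanol | COc1ccc(cc1)C(O)(Cc1cc(OCc2ccccc2)cc(OCc2ccccc2)c1)c1c(Br)cc(OC)cc1OC | intermediate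
8 | (Z)-2-[2-[3,5-bis(benzyloxy)phenyl]-1-(4-methoxyphenyl)ethenyl]-1-bromo-3,5-dimethoxybenzene | COc1ccc(cc1)/C(=C/c1cc(OCc2ccccc2)cc(OCc2ccccc2)c1)c1c(Br)cc(OC)cc1OC | intermediate
9 | (S)-2-[2-[3,5-bis(benzyloxy)phenyl]-1-(4-methoxyphenyl)ethyl]-1-bromo-3,5-dimethoxybenzene | COc1ccc(cc1)[C@H](Cc1cc(OCc2ccccc2)cc(OCc2ccccc2)c1)c1c(Br)cc(OC)cc1OC | intermediate
10 | (S)-5-[2-(2-bromo-4,6-dimethoxyphenyl)-2-(4-methoxyphenyl)ethyl]benzene-1,3-diol | COc1ccc(cc1)[C@H](Cc1cc(O)cc(O)c1)c1c(Br)cc(OC)cc1OC | intermediate
11 | (E)-[2-(4-methoxyphenyl)ethenyl]boronic acid | COc1ccc(/C=C/B(O)O)cc1 | starting material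
12 | (S)-5-[2-[2,4-dimethoxy-6-[(E)-2-(4-methoxyphenyl)ethenyl]phenyl]-2-(4-methoxyphenyl)ethyl]benzene-1,3-diol | COc1ccc([C@H](Cc2cc(O)cc(O)c2)c2c(/C=C/c3ccc(OC)cc3)cc(OC)cc2OC)cc1 | intermediate (key-step precursor)
13 | radical cation of 12, drawn in the limiting form with the charge on C8a and the spin on C7a | COc1ccc([C@H](Cc2cc(O)cc(O)c2)c2c([CH+][CH]c3ccc(OC)cc3)cc(OC)cc2OC)cc1 | intermediate (not isolated)
14 | seven-membered-ring radical with the C8a–C10b bond formed, spin on C7a, C11b hydroxyl free | COc1ccc([C@@H]2Cc3cc(O)cc(O)c3[C@H](c3cc(OC)cc(OC)c32)[CH]c2ccc(OC)cc2)cc1 | intermediate (not isolated)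
15 | seven-membered-ring 4-methoxybenzylic cation at C7a, C11b hydroxyl free | COc1ccc([C@@H]2Cc3cc(O)cc(O)c3[C@H](c3cc(OC)cc(OC)c32)[CH+]c2ccc(OC)cc2)cc1 | intermediate (not isolated)
16 | ampelopsin B 4a,11a,13a,4b-tetra-O-methyl ether, (7aS,8aS,7bS), C13b hydroxyl free, trans-dihydrofuran, C7b hydrogen anti to C8a hydrogen | COc1ccc([C@@H]2Cc3cc(O)cc4c3[C@H](c3cc(OC)cc(OC)c32)[C@@H](c2ccc(OC)cc2)O4)cc1 | intermediate (key-step product)
17 | ampelopsin B, (7aS,8aS,7bS) | Oc1ccc([C@@H]2Cc3cc(O)cc4c3[C@H](c3cc(O)cc(O)c32)[C@@H](c2ccc(O)cc2)O4)cc1 | target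

**Step count and risks**

Total step count: 9. Longest linear sequence: 8 steps (steps 1, 3, 4, 5, 6, 7, 8, 9 from 1-bromo-3,5-dimethoxybenzene; the branch from 4 through steps 2 to 9 is equally long).

Steps most likely to fail:

Step 8 (the proposed new method). What may go wrong:
- bimolecular coupling of the stilbene radical cation instead of intramolecular capture;
- oxidation of the doubly benzylic C7b–H bond or of the phenolic product;
- closure on the other face of C8a.

Fallback with known chemistry, setting out from 10: Mizoroki–Heck coupling with 4-acetoxystyrene (Pd(OAc)2, P(o-tol)3, Et3N, DMF, 100 °C) should give 4-[(E)-2-[2-[(S)-2-(3,5-dihydroxyphenyl)-1-(4-methoxyphenyl)ethyl]-3,5-dimethoxyphenyl]ethenyl]phenyl acetate F1. Methanolysis (K2CO3, MeOH) should free the 4-hydroxystilbene (S)-5-[2-[2-[(E)-2-(4-hydroxyphenyl)ethenyl]-4,6-dimethoxyphenyl]-2-(4-methoxyphenyl)ethyl]benzene-1,3-diol F2. Chemical one-electron oxidation of F2 (Ag2O, acetone/CH2Cl2, high dilution) then follows the known biomimetic coupling of 4-hydroxystilbenes with resorcinol rings to 2,3-dihydrobenzofurans: the phenoxyl radical of ring A carries spin at C8a and bonds to C10b of the neighbouring resorcinol, and the para-quinone methide left at C7a is closed by the C11b hydroxyl. This should give ampelopsin B 11a,13a,4b-tri-O-methyl ether F3, which BBr3 demethylates. The fallback comes back to the route at 17.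

Step 5. What may go wrong:
- slow hydrogen uptake at an alkene shielded on both faces by the perpendicular 2,6-disubstituted ring;
- acid-induced E/Z isomerisation before reduction, which erodes the enantioselectivity.

Fallback, setting out from 7: ionic hydrogenation (Et3SiH, CF3CO2H, CH2Cl2, 0 °C) reduces the tertiary bis-benzylic cation with no demand on alkene geometry and should give the racemate rac-2-[2-[3,5-bis(benzyloxy)phenyl]-1-(4-methoxyphenyl)ethyl]-1-bromo-3,5-dimethoxybenzene F4. Preparative chromatography on a chiral stationary phase (amylose-based column, CO2/MeOH) separates it. The (R) enantiomer (R)-2-[2-[3,5-bis(benzyloxy)phenyl]-1-(4-methoxyphenyl)ethyl]-1-bromo-3,5-dimethoxybenzene F5 is set aside, and the (S) enantiomer is 9, where the fallback comes back to the route.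

Step 3. What may go wrong:
- Wurtz coupling while the benzylic magnesium reagent forms;
- failure of the carbon nucleophile to reach the carbonyl flanked by bromine and methoxy, with electron-transfer reduction of the ketone instead.

Fallback, setting out from 3: McMurry cross-coupling with commercial 3,5-bis(benzyloxy)benzaldehyde (TiCl4, Zn, pyridine, THF, reflux) joins the two carbonyl carbons reductively through ketyl intermediates, so no nucleophile has to approach the shielded carbon and the aryl bromide is tolerated. After equilibration of the geometry with catalytic TsOH, the triarylethene obtained is 8, where the fallback comes back to the route, replacing steps 3 and 4. It makes no compound outside the list (F0).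

**Further compounds**

F1 | step 8 | 4-[(E)-2-[2-[(S)-2-(3,5-dihydroxyphenyl)-1-(4-methoxyphenyl)ethyl]-3,5-dimethoxyphenyl]ethenyl]phenyl acetate | COc1ccc(cc1)[C@H](Cc1cc(O)cc(O)c1)c1c(/C=C/c2ccc(OC(C)=O)cc2)cc(OC)cc1OC
F2 | step 8 | (S)-5-[2-[2-[(E)-2-(4-hydroxyphenyl)ethenyl]-4,6-dimethoxyphenyl]-2-(4-methoxyphenyl)ethyl]benzene-1,3-diol | COc1ccc(cc1)[C@H](Cc1cc(O)cc(O)c1)c1c(/C=C/c2ccc(O)cc2)cc(OC)cc1OC
F3 | step 8 | ampelopsin B 11a,13a,4b-tri-O-methyl ether, (7aS,8aS,7bS) | COc1ccc([C@@H]2Cc3cc(O)cc4c3[C@H](c3cc(OC)cc(OC)c32)[C@@H](c2ccc(O)cc2)O4)cc1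
F4 | step 5 | rac-2-[2-[3,5-bis(benzyloxy)phenyl]-1-(4-methoxyphenyl)ethyl]-1-bromo-3,5-dimethoxybenzene | COc1ccc(cc1)C(Cc1cc(OCc2ccccc2)cc(OCc2ccccc2)c1)c1c(Br)cc(OC)cc1OC
F5 | step 5 | (R)-2-[2-[3,5-bis(benzyloxy)phenyl]-1-(4-methoxyphenyl)ethyl]-1-bromo-3,5-dimethoxybenzene | COc1ccc(cc1)[C@@H](Cc1cc(OCc2ccccc2)cc(OCc2ccccc2)c1)c1c(Br)cc(OC)cc1OC
F0 | step 3 | none | none
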